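The synthesis rests on cutting the two salicylate-type C–O bonds, ring A C2'–OH and ring B C6–OH, and adding them last to an already assembled depside. Each of these carbons lies ortho to an ester carbonyl whose other ortho carbon is filled (C6' methyl on ring A, C2 heptyl on ring B). Each carbonyl can therefore guide ruthenium to one C–H bond only, and a single operation oxygenates both rings. The precursor is the 2',6-dideoxy depside, built from two simple para-oxygenated benzoates. Its acid is masked as a trichloroethyl ester and its C4' phenol as a trichloroethyl carbonate; zinc removes both masks in the final step.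

Key step: step 7

Numbering used:
- Ring A is the benzoyl ring. C1' carries the depside carbonyl, C6' the methyl group, C4' the para oxygen, and C2' is the site to be oxygenated. Systematic names of the deoxy compounds call the same methyl carbon C2.
- Ring B is the benzoic acid ring. C1 carries the carboxyl carbon, C2 the heptyl chain, C4 the depside oxygen, and C6 is the site to be oxygenated.
- The target has no stereocentre.

Assumption: in step 7 the ring B site, served by the more basic alkyl ester carbonyl, is taken to react first; the order of the two oxygenations has no bearing on the product.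

Step 1
Reactants: 1 methyl 2-bromo-4-hydroxybenzoate; 2 1-heptyne
Product: 3 methyl 2-(hept-1-yn-1-yl)-4-hydroxybenzoate
Conditions: PdCl2(PPh3)2 (3 mol%), CuI (6 mol%), Et3N–DMF, 70 °C, argon
Reagents that add atoms: 1-heptyne (2), C#CCCCCC
Why: Sonogashira coupling; the ortho ester speeds oxidative addition of the C–Br bond to zerovalent palladium, and the phenol, meta to bromine, is tolerated under amine base.

Step 2
Reactants: 3 methyl 2-(hept-1-yn-1-yl)-4-hydroxybenzoate
Product: 4 methyl 2-heptyl-4-hydroxybenzoate
Conditions: H2 (1 atm), Pd/C (10 wt%), EtOAc–MeOH, rt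
Reagents that add atoms: none
Why: Heterogeneous catalytic hydrogenation saturates the alkyne to the heptyl chain, and it is placed here because no C–Cl bond that palladium and hydrogen could cleave is yet present.

Step 3
Reactants: 4 methyl 2-heptyl-4-hydroxybenzoate
Product: 5 2-heptyl-4-hydroxybenzoic acid
Conditions: NaOH (5 equiv), MeOH–H2O, reflux; then 2 M HCl
Reagents that add atoms: sodium hydroxide, [Na+].[OH-]
Why: Saponification by acyl–oxygen cleavage of a benzoate with only one ortho substituent; the para phenoxide slows it, but excess base at reflux should carry it through.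

Step 4
Reactants: 5 2-heptyl-4-hydroxybenzoic acid; 6 2,2,2-trichloroethanol
Product: 7 2,2,2-trichloroethyl 2-heptyl-4-hydroxybenzoate
Conditions: 6 (5 equiv), TsOH·H2O (0.2 equiv), toluene, reflux, Dean–Stark trap
Reagents that add atoms: 2,2,2-trichloroethanol (6), OCC(Cl)(Cl)Cl
Why: Fischer esterification with azeotropic removal of water; phenols are not acylated under acid-catalysed equilibrium conditions, so only the carboxyl group reacts and the C4 phenol stays free for step 6.

Step 5
Reactants: 8 4-hydroxy-2-methylbenzoic acid; 9 2,2,2-trichloroethyl chloroformate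
Product: 10 2-methyl-4-(2,2,2-trichloroethoxycarbonyloxy)benzoic acid
Conditions: NaOH (2.05 equiv), H2O–THF, 0 °C, 9 (1.1 equiv); then 1 M HCl
Reagents that add atoms: 2,2,2-trichloroethyl chloroformate (9), O=C(Cl)OCC(Cl)(Cl)Cl
Why: Schotten–Baumann O-acylation; in the dianion the phenoxide is the better nucleophile, any mixed carbonic anhydride at the carboxylate is hydrolysed by the aqueous medium, and the base is used up so the new carbonate does not sit in alkali.

Step 6
Reactants: 10 2-methyl-4-(2,2,2-trichloroethoxycarbonyloxy)benzoic acid; 7 2,2,2-trichloroethyl 2-heptyl-4-hydroxybenzoate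
Product: 12 2,2,2-trichloroethyl 2-heptyl-4-{[2-methyl-4-(2,2,2-trichloroethoxycarbonyloxy)benzoyl]oxy}benzoate, via acid chloride 11 (not isolated)
Conditions: (COCl)2, cat. DMF, CH2Cl2, 0 °C to rt, evaporate; then 7, pyridine (3 equiv), CH2Cl2, 0 °C to rt
Reagents that add atoms: none
Why: Acid chloride formation through the Vilsmeier-type chloroiminium species, then pyridine-mediated O-acylation of the phenol (the classical depside esterification); the acyl chloride is far more electrophilic than the aryl carbonate, so the carbonate should not be transferred.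

Step 7
Reactants: 12 2,2,2-trichloroethyl 2-heptyl-4-{[2-methyl-4-(2,2,2-trichloroethoxycarbonyloxy)benzoyl]oxy}benzoate
Product: 15 2,2,2-trichloroethyl 2-heptyl-6-hydroxy-4-{[2-hydroxy-6-methyl-4-(2,2,2-trichloroethoxycarbonyloxy)benzoyl]oxy}benzoate, via ring B mono(trifluoroacetate) 13 (not isolated), via bis(trifluoroacetate) 14 (not isolated)
Conditions: [RuCl2(p-cymene)]2 (5 mol%), AgOCOCF3 (20 mol%), PhI(OCOCF3)2 (3 equiv, two portions), TFA–TFAA (3:2), 70 °C; evaporate; then THF–H2O, rt
Reagents that add atoms: phenyliodine bis(trifluoroacetate), O=C(OI(OC(=O)C(F)(F)F)c1ccccc1)C(F)(F)F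
Why: Proposed new method: the chloride ligands are exchanged for trifluoroacetate, an ester carbonyl oxygen binds the divalent ruthenium centre, and carboxylate-assisted metalation of the neighbouring ortho C–H bond gives a five-membered ruthenacycle (Ru, O, carbonyl C, ipso C, ortho C). PhI(OCOCF3)2 oxidises this metallacycle to tetravalent ruthenium, C–O reductive elimination releases the aryl trifluoroacetate, and the cycle then runs again at the second ester, so 12 passes through 13 to 14 before neutral hydrolysis gives 15. The closest known reaction type is the ruthenium-catalysed ortho C–H hydroxylation of alkyl benzoates, ortho-alkyl ones included, in TFA–TFAA; what is new is its double use in one molecule and direction by an aryl (depside) ester. No ring is closed and no stereocentre is formed. The step needs site selectivity for ring A C2'–H and ring B C6–H over ring B C3/C5 and ring A C3'/C5': the wanted sites are reached through five-membered chelates, the unwanted ones only through looser six-membered chelates from the phenoxy side of the depside ester or from the very weakly basic trichloroethyl carbonate, and the C6' methyl and C2 heptyl groups block the only other benzoyl-side positions. Because every ring oxygen is acylated and TFAA caps each new phenol at once, the rings stay too electron-poor for undirected oxidation by the trivalent iodine reagent, and neither trichloroethyl group has an acid-labile or oxidisable site.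

Step 8
Reactants: 15 2,2,2-trichloroethyl 2-heptyl-6-hydroxy-4-{[2-hydroxy-6-methyl-4-(2,2,2-trichloroethoxycarbonyloxy)benzoyl]oxy}benzoate
Product: 16 4-[(2,4-dihydroxy-6-methylbenzoyl)oxy]-2-heptyl-6-hydroxybenzoic acid (target)
Conditions: activated Zn dust (20 equiv), AcOH–THF, rt; filter, wash with 1 M HCl
Reagents that add atoms: none
Why: Reductive β-elimination of 2,2,2-trichloroethyl groups (zinc reduces a C–Cl bond and the carboxylate or carbonate is expelled, the carbonate then losing CO2) frees acid and phenol together, while the aryl ester and the decarboxylation-prone salicylic acid are left alone at room temperature.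

Compound list
1 | methyl 2-bromo-4-hydroxybenzoate | COC(=O)c1ccc(O)cc1Br | starting material
2 | 1-heptyne | C#CCCCCC | starting material
3 | methyl 2-(hept-1-yn-1-yl)-4-hydroxybenzoate | CCCCCC#Cc1cc(O)ccc1C(=O)OC | intermediate
4 | methyl 2-heptyl-4-hydroxybenzoate | CCCCCCCc1cc(O)ccc1C(=O)OC | intermediate
5 | 2-heptyl-4-hydroxybenzoic acid | CCCCCCCc1cc(O)ccc1C(=O)O | intermediate
6 | 2,2,2-trichloroethanol | OCC(Cl)(Cl)Cl | starting material
7 | 2,2,2-trichloroethyl 2-heptyl-4-hydroxybenzoate | CCCCCCCc1cc(O)ccc1C(=O)OCC(Cl)(Cl)Cl | intermediate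
8 | 4-hydroxy-2-methylbenzoic acid | Cc1cc(O)ccc1C(=O)O | starting material
9 | 2,2,2-trichloroethyl chloroformate | O=C(Cl)OCC(Cl)(Cl)Cl | starting material
10 | 2-methyl-4-(2,2,2-trichloroethoxycarbonyloxy)benzoic acid | Cc1cc(OC(=O)OCC(Cl)(Cl)Cl)ccc1C(=O)O | intermediate
11 | 2-methyl-4-(2,2,2-trichloroethoxycarbonyloxy)benzoyl chloride (not isolated) | Cc1cc(OC(=O)OCC(Cl)(Cl)Cl)ccc1C(=O)Cl | intermediate
12 | 2,2,2-trichloroethyl 2-heptyl-4-{[2-methyl-4-(2,2,2-trichloroethoxycarbonyloxy)benzoyl]oxy}benzoate | CCCCCCCc1cc(OC(=O)c2ccc(OC(=O)OCC(Cl)(Cl)Cl)cc2C)ccc1C(=O)OCC(Cl)(Cl)Cl | intermediate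
13 | 2,2,2-trichloroethyl 2-heptyl-4-{[2-methyl-4-(2,2,2-trichloroethoxycarbonyloxy)benzoyl]oxy}-6-(trifluoroacetoxy)benzoate (not isolated) | CCCCCCCc1cc(OC(=O)c2ccc(OC(=O)OCC(Cl)(Cl)Cl)cc2C)cc(OC(=O)C(F)(F)F)c1C(=O)OCC(Cl)(Cl)Cl | intermediate
14 | 2,2,2-trichloroethyl 2-heptyl-4-{[2-methyl-4-(2,2,2-trichloroethoxycarbonyloxy)-6-(trifluoroacetoxy)benzoyl]oxy}-6-(trifluoroacetoxy)benzoate (not isolated) | CCCCCCCc1cc(OC(=O)c2c(C)cc(OC(=O)OCC(Cl)(Cl)Cl)cc2OC(=O)C(F)(F)F)cc(OC(=O)C(F)(F)F)c1C(=O)OCC(Cl)(Cl)Cl | intermediate
15 | 2,2,2-trichloroethyl 2-heptyl-6-hydroxy-4-{[2-hydroxy-6-methyl-4-(2,2,2-trichloroethoxycarbonyloxy)benzoyl]oxy}benzoate | CCCCCCCc1cc(OC(=O)c2c(C)cc(OC(=O)OCC(Cl)(Cl)Cl)cc2O)cc(O)c1C(=O)OCC(Cl)(Cl)Cl | intermediate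
16 | 4-[(2,4-dihydroxy-6-methylbenzoyl)oxy]-2-heptyl-6-hydroxybenzoic acid (CNP0227363.0, achiral) | CCCCCCCc1cc(OC(=O)c2c(C)cc(O)cc2O)cc(O)c1C(=O)O | target

Total step count: 8
Longest linear sequence: 7 (steps 1, 2, 3, 4, 6, 7, 8)

Steps most likely to fail

1. Step 7.
- The weakly basic ester carbonyls may hold ruthenium too loosely for metalation. Metalation may drift to the phenoxy side. The hot acidic medium may transacylate the depside link.
- The fallback uses known chemistry and puts the oxygen atoms in place before the rings are joined, so the depside never meets the oxidation medium. It sets out from 7 and comes back at 16.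
- Acetylation of 7 (Ac2O, pyridine) gives 2,2,2-trichloroethyl 4-acetoxy-2-heptylbenzoate F1. A single hydroxylation directed by the alkyl ester alone, the established substrate class, is run under the conditions of step 7. It leads via the 6-trifluoroacetate F2 to 2,2,2-trichloroethyl 4-acetoxy-2-heptyl-6-hydroxybenzoate F3. Pyrrolidine (1 equiv, CH2Cl2, 0 °C) then removes the aryl acetate to give 2,2,2-trichloroethyl 2-heptyl-4,6-dihydroxybenzoate F4.
- Purchased orsellinic acid F5 is treated with 9 (2.2 equiv) under the conditions of step 5 to give 2-methyl-4,6-bis(2,2,2-trichloroethoxycarbonyloxy)benzoic acid F6. Oxalyl chloride with cat. DMF converts this into acid chloride F7.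
- F7 acylates F4 (pyridine, CH2Cl2) at the C4 hydroxyl, because the C6 hydroxyl is tied up in a hydrogen bond to the ester carbonyl. This gives the fully masked depside F8, and zinc in acetic acid as in step 8 gives 16.

2. Step 4.
- Esterification by the weakly nucleophilic alcohol may stall short of completion, and forcing it may set off self-condensation through the free phenol.
- The fallback replaces the equilibrium by irreversible acylation of the alcohol with an acid chloride while the phenol is masked. It sets out from 5 and comes back at 7.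
- Ac2O in pyridine with aqueous work-up gives 4-acetoxy-2-heptylbenzoic acid F9. Oxalyl chloride with cat. DMF gives 4-acetoxy-2-heptylbenzoyl chloride F10. Treatment with 6 and pyridine gives 2,2,2-trichloroethyl 4-acetoxy-2-heptylbenzoate F1, the compound already met above.
- Pyrrolidine (1 equiv, 0 °C) should cleave the aryl acetate much faster than the benzoate ester and give 7.

3. Step 5.
- The chloroformate or the newly formed aryl carbonate may be hydrolysed in aqueous alkali, or acylation at the carboxylate may start oligomerisation.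
- The fallback forms the carbonate without water on a temporarily esterified acid. It sets out from 8 and comes back at 10.
- N,N-dimethylformamide di-tert-butyl acetal (toluene, 80 °C) gives tert-butyl 4-hydroxy-2-methylbenzoate F11. Treatment with 9 and pyridine in CH2Cl2 gives tert-butyl 2-methyl-4-(2,2,2-trichloroethoxycarbonyloxy)benzoate F12. TFA in CH2Cl2 then removes the tert-butyl ester to give 10.

Further compounds
F1 | step 7 | 2,2,2-trichloroethyl 4-acetoxy-2-heptylbenzoate | CCCCCCCc1cc(OC(C)=O)ccc1C(=O)OCC(Cl)(Cl)Cl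
F2 | step 7 | 2,2,2-trichloroethyl 4-acetoxy-2-heptyl-6-(trifluoroacetoxy)benzoate | CCCCCCCc1cc(OC(C)=O)cc(OC(=O)C(F)(F)F)c1C(=O)OCC(Cl)(Cl)Cl
F3 | step 7 | 2,2,2-trichloroethyl 4-acetoxy-2-heptyl-6-hydroxybenzoate | CCCCCCCc1cc(OC(C)=O)cc(O)c1C(=O)OCC(Cl)(Cl)Cl
F4 | step 7 | 2,2,2-trichloroethyl 2-heptyl-4,6-dihydroxybenzoate | CCCCCCCc1cc(O)cc(O)c1C(=O)OCC(Cl)(Cl)Cl
F5 | step 7 | orsellinic acid (2,4-dihydroxy-6-methylbenzoic acid, purchased) | Cc1cc(O)cc(O)c1C(=O)O
F6 | step 7 | 2-methyl-4,6-bis(2,2,2-trichloroethoxycarbonyloxy)benzoic acid | Cc1cc(OC(=O)OCC(Cl)(Cl)Cl)cc(OC(=O)OCC(Cl)(Cl)Cl)c1C(=O)O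
F7 | step 7 | 2-methyl-4,6-bis(2,2,2-trichloroethoxycarbonyloxy)benzoyl chloride | Cc1cc(OC(=O)OCC(Cl)(Cl)Cl)cc(OC(=O)OCC(Cl)(Cl)Cl)c1C(=O)Cl
F8 | step 7 | 2,2,2-trichloroethyl 2-heptyl-6-hydroxy-4-{[2-methyl-4,6-bis(2,2,2-trichloroethoxycarbonyloxy)benzoyl]oxy}benzoate | CCCCCCCc1cc(OC(=O)c2c(C)cc(OC(=O)OCC(Cl)(Cl)Cl)cc2OC(=O)OCC(Cl)(Cl)Cl)cc(O)c1C(=O)OCC(Cl)(Cl)Cl
F9 | step 4 | 4-acetoxy-2-heptylbenzoic acid | CCCCCCCc1cc(OC(C)=O)ccc1C(=O)O
F10 | step 4 | 4-acetoxy-2-heptylbenzoyl chloride | CCCCCCCc1cc(OC(C)=O)ccc1C(=O)Cl
F11 | step 5 | tert-butyl 4-hydroxy-2-methylbenzoate | Cc1cc(O)ccc1C(=O)OC(C)(C)C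
F12 | step 5 | tert-butyl 2-methyl-4-(2,2,2-trichloroethoxycarbonyloxy)benzoate | Cc1cc(OC(=O)OCC(Cl)(Cl)Cl)ccc1C(=O)OC(C)(C)C
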